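There were 3 questions about these flasks, two orders and a yield, and I answered them from rates.

| flask | substrate | coupling partner | catalyst | time |
|---|---|---|---|---|
| alder | 0.0500 M | 0.0500 M | 0.00500 M |  |
| elm | 0.0250 M | 0.0250 M | 0.00500 M |  |
| oak | 0.0500 M | 0.0500 M | 0.00750 M |  |
| larch | 0.0750 M | 0.0500 M | 0.00500 M |  |
| cedar | 0.150 M | 0.0170 M | 0.00500 M | 4.9 min |

- alder run (time / min: [target] / M): 0.18: 0.00186; 0.53: 0.00459; 1.0: 0.00794; 1.6: 0.01192; 2.3: 0.01483; 3.1: 0.01758; 4.0: 0.01925; 4.9: 0.02027
- elm run (time / min: [target] / M): 0.18: 1.6 × 10⁻⁴; 0.53: 0.00191; 1.0: 0.00288; 1.6: 0.00468; 2.3: 0.00544; 3.1: 0.00682; 4.0: 0.00782; 4.9: 0.00825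
- oak run (time / min: [target] / M): 0.18: 0.00274; 0.53: 0.00701; 1.0: 0.01124; 1.6: 0.01606; 2.3: 0.01950; 3.1: 0.02225; 4.0: 0.02336; 4.9: 0.02425
- larch run (time / min: [target] / M): 0.18: 0.00246; 0.53: 0.00600; 1.0: 0.01059; 1.6: 0.01489; 2.3: 0.01861; 3.1: 0.02207; 4.0: 0.02411; 4.9: 0.02495

(scatter of a reading: 2 × 10⁻⁴ M)

1. order of the initial rate in [substrate], near the charge of the alder run, the rate being that where two percent of its substrate are target (one fixed amount of target, the same in the runs compared)
2. order of the initial rate in [coupling partner], near the charge of the alder run, the rate being that where two percent of its substrate are target
3. target in the cedar run at 4.9 min, as a share of the substrate charged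

- Overall: substrate + coupling partner -> target, with catalyst as catalyst.
- Constant volume, constant temperature.
- Bound and free are read together.
- An order is taken over about fifteen percent of the charge, up and down.

I began with the mean rate up to 1.0 min, the target read at that time divided by the time, as a stand-in for the rate at one fixed amount of target. In the alder run this mean rate was 0.00794 M min⁻¹. The larch run read 1.33 times as much target as the alder run at that time on 1.50 times the substrate, so I read an order in substrate of 0.710. The elm run, with both charges at 0.500 of those in the alder run, read 0.00288 M against 0.00794 M. The two orders therefore sum to 1.46, which left 0.753 for the coupling partner. These are rough readings.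

In the cedar run the substrate charge raises the alder rate by a factor of 2.18, and the coupling partner charge lowers it by a factor of 0.444, so I expected an opening rate of 0.00769 M min⁻¹. The coupling partner is the limiting reagent there, its charge being smaller than that of the substrate, so target can reach 11.3 % of the substrate at most. Dividing the opening rate by the partner charge gave a pace of 0.452 min⁻¹, treated as pseudo-first-order.

The slowing still had to be counted. In the alder run the same pace was 0.159 min⁻¹, and 40.5 % of the partner had become target by 4.9 min. I defined the working time as the time in which a rate falling in step with the remaining partner, from that opening pace, reaches the share actually reached: 3.27 min. It is shorter than the clock time, and the gap between the two stands for the slowing in the alder run beyond that fall. Pace times working time for the cedar run is 1.48, which takes 77.2 % of the way to the ceiling. My figure was therefore 8.76 % of the substrate.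

The forecast gave orders of 0.65 and 0.7 and a yield of 9.2 %, higher than mine, with the words “That suggests catalyst dying, with about 3 min of effective time by 4.9 min.”

The cedar run gave 6.77 %, with orders of 0.73 and 0.73.

    catalyst + substrate + coupling partner → target + catalyst (2328 L² mol⁻² min⁻¹)
    target → decomposed product (0.1086 min⁻¹)
    substrate + coupling partner ⇌ idle substrate-reagent adduct, settled at all times (24.60 L mol⁻¹)

That yield is less than my figure by 2 percentage points, and the equations include a loss of target to decomposed product with a constant of 0.109 min⁻¹. Read backwards, the cedar yield means a working time of 2.01 min, shorter than that of the alder run. Applied to the larch run at its pace of 0.212 min⁻¹, the alder working time gives 0.0250 M of target at 4.9 min, against a reading of 0.02495 M.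

Readings and results were generated by integration for an exercise, and the scatter is random.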